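The route rests on opening lactone ring A of the 5,7-dihydroxy half at carbonyl carbon C2, the single carbon that links phenol oxygen O1 to C3; the C3–C4 bond is traced back to the double bond of a Z-configured 1,1-diarylalkene. One palladium-catalysed cyclocarbonylation of this 2-alkenylphenol puts hydrogen on C4 and CO on C3 from the same face and closes ring A, making C2–C3, C2–O1 and both cis stereocentres. The substrate comes from a 4-arylcoumarin, whose ring fixes the alkene geometry, and carries the future C2' as a dimethyl acetal. The acetal is later turned into an acetic acid, onto which lactone ring B is annulated with an o-quinone methide before global hydrogenolysis.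

Key step: step 5

Remark on the chemistry: a free 2-hydroxyethyl chain next to the aryl lactone would be expected to translactonise to a γ-butyrolactone, so the chain end passes through the key step at the aldehyde oxidation level as a dimethyl acetal; the carbon skeleton of substrate and product is unchanged. Unprimed locants refer to the ring-A chroman-2-one, primed locants to the ring-B chroman-2-one.

Step 1
Reactants: 1 phloroglucinol; 2 ethyl 3-(4-hydroxyphenyl)-3-oxopropanoate
Product: 3 5,7-dihydroxy-4-(4-hydroxyphenyl)-2H-chromen-2-one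
Conditions: CF3CO2H, reflux
Reagents that add atoms: none
Why: Pechmann condensation (transesterification, intramolecular hydroxyalkylation, dehydration) of the symmetric, highly nucleophilic triphenol with the β-keto ester should give one 4-arylcoumarin, whose ring holds C4a and C2 on the same side of C3=C4.

Step 2
Reactants: 3 5,7-dihydroxy-4-(4-hydroxyphenyl)-2H-chromen-2-one
Product: 4 5,7-bis(benzyloxy)-4-[4-(benzyloxy)phenyl]-2H-chromen-2-one
Conditions: BnBr, K2CO3, DMF, 60 °C
Reagents that add atoms: benzyl bromide, BrCc1ccccc1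
Why: Williamson etherification masks the three phenols as benzyl ethers, which tolerate hydride, ylide and carbonylation conditions and can all be removed together by hydrogenolysis at the end.

Step 3
Reactants: 4 5,7-bis(benzyloxy)-4-[4-(benzyloxy)phenyl]-2H-chromen-2-one
Product: 5 5,7-bis(benzyloxy)-4-[4-(benzyloxy)phenyl]-2H-chromen-2-ol
Conditions: iBu2AlH, CH2Cl2, −78 °C; aqueous KNaC4H4O6 (potassium sodium tartrate)
Reagents that add atoms: none
Why: Partial lactone reduction with iBu2AlH stops at the aluminium hemiacetal at low temperature and should give the lactol on work-up, with the endocyclic C3=C4 bond and thus the ring A/C2 cis relationship untouched.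

Step 4
Reactants: 5 5,7-bis(benzyloxy)-4-[4-(benzyloxy)phenyl]-2H-chromen-2-ol
Product: 8 3,5-bis(benzyloxy)-2-[(1Z)-1-[4-(benzyloxy)phenyl]-4,4-dimethoxybut-1-en-1-yl]phenol, via (Z)-enal 6 (not isolated), via dienyl methyl ether 7 (not isolated)
Conditions: Ph3P(CH2OMe)Cl, KOtBu, THF, 0 °C to rt; then AcOH, MeOH, pyridinium p-toluenesulfonate (cat.), 0 °C to rt
Reagents that add atoms: (methoxymethylene)triphenylphosphorane, COC=P(c1ccccc1)(c1ccccc1)c1ccccc1 (made in the flask from (methoxymethyl)triphenylphosphonium chloride, COC[P+](c1ccccc1)(c1ccccc1)c1ccccc1.[Cl-]); methanol, CO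
Why: The base opens the lactol to its phenoxide (Z)-enal and a Wittig reaction adds one carbon as an enol ether, to which methanol then adds under mild acid catalysis by protonation at the carbon next to C3 (C4 being a fully substituted diaryl carbon), so that the acetal should form with the Z geometry inherited from the coumarin.

Step 5
Reactants: 8 3,5-bis(benzyloxy)-2-[(1Z)-1-[4-(benzyloxy)phenyl]-4,4-dimethoxybut-1-en-1-yl]phenol; 9 carbon monoxide
Product: 10 (3S,4S)-5,7-bis(benzyloxy)-4-[4-(benzyloxy)phenyl]-3-(2,2-dimethoxyethyl)chroman-2-one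
Conditions: Pd(OAc)2 (5 mol %), DIOP (10 mol %; whichever enantiomer gives 3S,4S), CO/H2 (5:1, 40 bar), toluene, 100 °C
Reagents that add atoms: carbon monoxide 9, [C-]#[O+]
Why: A hydride of divalent palladium, formed from Pd(OAc)2, the bisphosphine, H2 and the phenol, adds across C3=C4 with hydrogen going to the diaryl carbon C4 and palladium to the less hindered C3, CO inserts into the C3–Pd bond with retention, and the neighbouring phenol takes over the acyl group, which releases zerovalent palladium. This is the known palladium-catalysed cyclocarbonylation (intramolecular hydroesterification) of 2-alkenylphenols to 3,4-dihydrocoumarins, applied here to a trisubstituted alkene with a chiral ligand. Ring A closes by 6-exo-trig acyl substitution of the phenol oxygen at C2, so that C2–C3 and C2–O1 are the new bonds. Both new bonds at C3 and C4 are made suprafacially, so the Z alkene, in which ring A and the chain lie on the same side, can only lead to the 3,4-cis lactone, and the chiral bisphosphine selects the alkene face that gives 3S,4S. The step needs acylation at C3, no E/Z scrambling and no chain walking: the alternative benzofuranone with a fully substituted C4 is disfavoured by the two aryl groups, the absence of added acid keeps the electron-rich alkene and the acetal from ionising, and high CO pressure with the phenol held next to the acyl group should make capture faster than β-hydride elimination.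

Step 6
Reactants: 10 (3S,4S)-5,7-bis(benzyloxy)-4-[4-(benzyloxy)phenyl]-3-(2,2-dimethoxyethyl)chroman-2-one
Product: 11 2-{(3S,4S)-5,7-bis(benzyloxy)-4-[4-(benzyloxy)phenyl]-2-oxochroman-3-yl}acetaldehyde
Conditions: 1 M aqueous HCl, acetone, rt
Reagents that add atoms: water, O
Why: Acid-catalysed acetal hydrolysis unmasks the aldehyde, which cannot translactonise onto the aryl lactone as an alcohol would, under conditions that neither enolise C3 nor cleave benzyl ethers.

Step 7
Reactants: 11 2-{(3S,4S)-5,7-bis(benzyloxy)-4-[4-(benzyloxy)phenyl]-2-oxochroman-3-yl}acetaldehyde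
Product: 12 2-{(3S,4S)-5,7-bis(benzyloxy)-4-[4-(benzyloxy)phenyl]-2-oxochroman-3-yl}acetic acid
Conditions: NaClO2, NaH2PO4, 2-methylbut-2-ene, t-BuOH/H2O, 0 °C to rt
Reagents that add atoms: sodium chlorite, [Na+].[O-]Cl=O
Why: Pinnick oxidation converts the aldehyde to the acid in a weakly acidic buffer, with the alkene scavenging hypochlorous acid so that the electron-rich rings and the C3 stereocentre should be left alone.

Step 8
Reactants: 13 2,3,4-trihydroxybenzaldehyde
Product: 14 2,3,4-tris(benzyloxy)benzaldehyde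
Conditions: BnBr, K2CO3, DMF, 60 °C
Reagents that add atoms: benzyl bromide, BrCc1ccccc1
Why: Williamson etherification protects all three phenols so that the aldehyde can next be exchanged for oxygen.

Step 9
Reactants: 14 2,3,4-tris(benzyloxy)benzaldehyde
Product: 16 2,3,4-tris(benzyloxy)phenol, via aryl formate 15 (not isolated)
Conditions: mCPBA, CH2Cl2, rt; then KOH, MeOH/H2O, 0 °C
Reagents that add atoms: 3-chloroperbenzoic acid, OOC(=O)c1cccc(Cl)c1
Why: Baeyer–Villiger oxidation of the aldehyde proceeds with migration of the electron-rich aryl group (ortho and para alkoxy donors) to the formate, which is saponified to the phenol.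

Step 10
Reactants: 16 2,3,4-tris(benzyloxy)phenol
Product: 17 3,4,5-tris(benzyloxy)-2-hydroxybenzaldehyde
Conditions: MgCl2, Et3N, (CH2O)n, MeCN, reflux
Reagents that add atoms: formaldehyde (as paraformaldehyde), C=O
Why: Magnesium-mediated ortho-formylation delivers formaldehyde through the magnesium phenoxide to the only free ortho position, and a second formaldehyde oxidises the benzylic alkoxide by hydride transfer to the salicylaldehyde.

Step 11
Reactants: 17 3,4,5-tris(benzyloxy)-2-hydroxybenzaldehyde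
Product: 18 2,3,4,5-tetrakis(benzyloxy)benzaldehyde
Conditions: BnBr, K2CO3, DMF, 60 °C
Reagents that add atoms: benzyl bromide, BrCc1ccccc1
Why: Williamson etherification of the chelated phenol completes the protection of four contiguous oxygens.

Step 12
Reactants: 18 2,3,4,5-tetrakis(benzyloxy)benzaldehyde
Product: 20 2,3,4,5-tetrakis(benzyloxy)phenol, via aryl formate 19 (not isolated)
Conditions: mCPBA, CH2Cl2, rt; then KOH, MeOH/H2O, 0 °C
Reagents that add atoms: 3-chloroperbenzoic acid, OOC(=O)c1cccc(Cl)c1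
Why: A second Baeyer–Villiger oxidation with aryl migration and formate saponification installs the fifth ring oxygen as the free phenol that will become O1'.

Step 13
Reactants: 20 2,3,4,5-tetrakis(benzyloxy)phenol; 21 4-(benzyloxy)benzaldehyde
Product: 23 3,4,5,6-tetrakis(benzyloxy)-2-{[4-(benzyloxy)phenyl](4-methylbenzenesulfonyl)methyl}phenol, via diarylmethanol 22 (not isolated)
Conditions: TolSO2Na, HCO2H, CH2Cl2/H2O, rt
Reagents that add atoms: sodium 4-methylbenzenesulfinate, Cc1ccc(cc1)S(=O)[O-].[Na+]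
Why: In this acid-mediated three-component condensation the phenol is hydroxyalkylated (Friedel–Crafts) at its only unsubstituted ring position and the carbinol, ionised by formic acid to a benzhydryl cation that both electron-rich rings stabilise, is captured at carbon by the sulfinate sulfur (SN1 substitution), which should give a bench-stable, racemic sulfone whose stereocentre is erased again in step 14.

Step 14
Reactants: 12 2-{(3S,4S)-5,7-bis(benzyloxy)-4-[4-(benzyloxy)phenyl]-2-oxochroman-3-yl}acetic acid; 23 3,4,5,6-tetrakis(benzyloxy)-2-{[4-(benzyloxy)phenyl](4-methylbenzenesulfonyl)methyl}phenol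
Product: 26 (3R,3'S,4S,4'R)-5,5',6',7,7',8'-hexakis(benzyloxy)-4,4'-bis[4-(benzyloxy)phenyl]-[3,3'-bichromane]-2,2'-dione, via acyl imidazole 24 (not isolated), via o-quinone methide 25 (not isolated)
Conditions: 12, CDI, THF, rt; added to 23, Cs2CO3, (5aS,10bR)-2-mesityl-5a,10b-dihydro-4H,6H-indeno[2,1-b][1,2,4]triazolo[4,3-d][1,4]oxazin-2-ium tetrafluoroborate (15 mol %), THF, 0 °C to rt
Reagents that add atoms: none
Why: In this carbene-catalysed formal [4+2] annulation the triazolylidene converts the acyl imidazole into a (Z)-azolium enolate, which adds to the o-quinone methide that Cs2CO3 sets free from the sulfone by 1,4-elimination of sulfinate, through an endo hetero-Diels–Alder-type transition state, and lactonises with loss of the carbene, so that C3' and C4' should form cis, with the catalyst enantiomer steering the quinone methide to the Si face of the enolate carbon to give 3'S,4'R.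

Step 15
Reactants: 26 (3R,3'S,4S,4'R)-5,5',6',7,7',8'-hexakis(benzyloxy)-4,4'-bis[4-(benzyloxy)phenyl]-[3,3'-bichromane]-2,2'-dione
Product: 27 (3R,3'S,4S,4'R)-5,5',6',7,7',8'-hexahydroxy-4,4'-bis(4-hydroxyphenyl)-[3,3'-bichromane]-2,2'-dione
Conditions: H2 (1 atm), Pd/C (10 % Pd on carbon), THF/EtOAc, rt; work-up under argon
Reagents that add atoms: none
Why: Neutral hydrogenolysis of the eight benzyl ethers over palladium on carbon should leave both lactones and all four stereocentres untouched and give the octaphenol, which is kept under argon because the tetrahydroxylated ring is oxidised easily by air.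

Compound list
1 | phloroglucinol (benzene-1,3,5-triol) | Oc1cc(O)cc(O)c1 | starting material
2 | ethyl 3-(4-hydroxyphenyl)-3-oxopropanoate | CCOC(=O)CC(=O)c1ccc(O)cc1 | starting material
3 | 5,7-dihydroxy-4-(4-hydroxyphenyl)-2H-chromen-2-one | O=C1C=C(c2ccc(O)cc2)c2c(O)cc(O)cc2O1 | intermediate
4 | 5,7-bis(benzyloxy)-4-[4-(benzyloxy)phenyl]-2H-chromen-2-one | O=C1C=C(c2ccc(OCc3ccccc3)cc2)c2c(OCc3ccccc3)cc(OCc3ccccc3)cc2O1 | intermediate
5 | 5,7-bis(benzyloxy)-4-[4-(benzyloxy)phenyl]-2H-chromen-2-ol (racemic lactol) | OC1C=C(c2ccc(OCc3ccccc3)cc2)c2c(OCc3ccccc3)cc(OCc3ccccc3)cc2O1 | intermediate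
6 | (2Z)-3-[2,4-bis(benzyloxy)-6-hydroxyphenyl]-3-[4-(benzyloxy)phenyl]prop-2-enal (open form of 5, present as phenoxide) | O=C/C=C(\c1c(O)cc(OCc2ccccc2)cc1OCc1ccccc1)c1ccc(OCc2ccccc2)cc1 | intermediate
7 | 3,5-bis(benzyloxy)-2-[(1Z)-1-[4-(benzyloxy)phenyl]-4-methoxybuta-1,3-dien-1-yl]phenol (enol ether double bond as E/Z mixture) | COC=C/C=C(\c1c(O)cc(OCc2ccccc2)cc1OCc1ccccc1)c1ccc(OCc2ccccc2)cc1 | intermediate
8 | 3,5-bis(benzyloxy)-2-[(1Z)-1-[4-(benzyloxy)phenyl]-4,4-dimethoxybut-1-en-1-yl]phenol (ring A cis to the chain) | Oc1cc(OCc2ccccc2)cc(OCc2ccccc2)c1/C(c1ccc(OCc2ccccc2)cc1)=C\CC(OC)OC | intermediate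
9 | carbon monoxide | [C-]#[O+] | starting material
10 | (3S,4S)-5,7-bis(benzyloxy)-4-[4-(benzyloxy)phenyl]-3-(2,2-dimethoxyethyl)chroman-2-one (3,4-cis) | O=C1Oc2cc(OCc3ccccc3)cc(OCc3ccccc3)c2[C@H](c2ccc(OCc3ccccc3)cc2)[C@@H]1CC(OC)OC | intermediate
11 | 2-{(3S,4S)-5,7-bis(benzyloxy)-4-[4-(benzyloxy)phenyl]-2-oxochroman-3-yl}acetaldehyde | O=C1Oc2cc(OCc3ccccc3)cc(OCc3ccccc3)c2[C@H](c2ccc(OCc3ccccc3)cc2)[C@@H]1CC=O | intermediate
12 | 2-{(3S,4S)-5,7-bis(benzyloxy)-4-[4-(benzyloxy)phenyl]-2-oxochroman-3-yl}acetic acid | O=C1Oc2cc(OCc3ccccc3)cc(OCc3ccccc3)c2[C@H](c2ccc(OCc3ccccc3)cc2)[C@@H]1CC(=O)O | intermediate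
13 | 2,3,4-trihydroxybenzaldehyde | O=Cc1ccc(O)c(O)c1O | starting material
14 | 2,3,4-tris(benzyloxy)benzaldehyde | O=Cc1ccc(OCc2ccccc2)c(OCc2ccccc2)c1OCc1ccccc1 | intermediate
15 | 2,3,4-tris(benzyloxy)phenyl formate | O=COc1ccc(OCc2ccccc2)c(OCc2ccccc2)c1OCc1ccccc1 | intermediate
16 | 2,3,4-tris(benzyloxy)phenol | Oc1ccc(OCc2ccccc2)c(OCc2ccccc2)c1OCc1ccccc1 | intermediate
17 | 3,4,5-tris(benzyloxy)-2-hydroxybenzaldehyde | O=Cc1cc(OCc2ccccc2)c(OCc2ccccc2)c(OCc2ccccc2)c1O | intermediate
18 | 2,3,4,5-tetrakis(benzyloxy)benzaldehyde | O=Cc1cc(OCc2ccccc2)c(OCc2ccccc2)c(OCc2ccccc2)c1OCc1ccccc1 | intermediate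
19 | 2,3,4,5-tetrakis(benzyloxy)phenyl formate | O=COc1cc(OCc2ccccc2)c(OCc2ccccc2)c(OCc2ccccc2)c1OCc1ccccc1 | intermediate
20 | 2,3,4,5-tetrakis(benzyloxy)phenol | Oc1cc(OCc2ccccc2)c(OCc2ccccc2)c(OCc2ccccc2)c1OCc1ccccc1 | intermediate
21 | 4-(benzyloxy)benzaldehyde | O=Cc1ccc(OCc2ccccc2)cc1 | starting material
22 | 3,4,5,6-tetrakis(benzyloxy)-2-{[4-(benzyloxy)phenyl](hydroxy)methyl}phenol (racemic) | OC(c1ccc(OCc2ccccc2)cc1)c1c(O)c(OCc2ccccc2)c(OCc2ccccc2)c(OCc2ccccc2)c1OCc1ccccc1 | intermediate
23 | 3,4,5,6-tetrakis(benzyloxy)-2-{[4-(benzyloxy)phenyl](4-methylbenzenesulfonyl)methyl}phenol (racemic) | Cc1ccc(cc1)S(=O)(=O)C(c1ccc(OCc2ccccc2)cc1)c1c(O)c(OCc2ccccc2)c(OCc2ccccc2)c(OCc2ccccc2)c1OCc1ccccc1 | intermediate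
24 | (3S,4S)-5,7-bis(benzyloxy)-4-[4-(benzyloxy)phenyl]-3-[2-(1H-imidazol-1-yl)-2-oxoethyl]chroman-2-one | O=C1Oc2cc(OCc3ccccc3)cc(OCc3ccccc3)c2[C@H](c2ccc(OCc3ccccc3)cc2)[C@@H]1CC(=O)n1ccnc1 | intermediate
25 | 2,3,4,5-tetrakis(benzyloxy)-6-[4-(benzyloxy)benzylidene]cyclohexa-2,4-dien-1-one (o-quinone methide; exocyclic geometry not fixed) | O=C1C(OCc2ccccc2)=C(OCc2ccccc2)C(OCc2ccccc2)=C(OCc2ccccc2)C1=Cc1ccc(OCc2ccccc2)cc1 | intermediate
26 | (3R,3'S,4S,4'R)-5,5',6',7,7',8'-hexakis(benzyloxy)-4,4'-bis[4-(benzyloxy)phenyl]-[3,3'-bichromane]-2,2'-dione (3,4-cis and 3',4'-cis) | O=C1Oc2cc(OCc3ccccc3)cc(OCc3ccccc3)c2[C@H](c2ccc(OCc3ccccc3)cc2)[C@@H]1[C@H]1C(=O)Oc2c(OCc3ccccc3)c(OCc3ccccc3)c(OCc3ccccc3)c(OCc3ccccc3)c2[C@H]1c1ccc(OCc2ccccc2)cc1 | intermediate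
27 | (3R,3'S,4S,4'R)-5,5',6',7,7',8'-hexahydroxy-4,4'-bis(4-hydroxyphenyl)-[3,3'-bichromane]-2,2'-dione | O=C1Oc2cc(O)cc(O)c2[C@H](c2ccc(O)cc2)[C@@H]1[C@H]1C(=O)Oc2c(O)c(O)c(O)c(O)c2[C@H]1c1ccc(O)cc1 | target

Total step count: 15. Longest linear sequence: 9 steps (steps 1 to 7, 14 and 15); the ring-B branch (steps 8 to 13, then 14 and 15) is 8 steps long.

Steps most likely to fail

Step 5. Reversible hydropalladation may scramble the alkene geometry, palladium may walk along the chain towards the acetal before CO is inserted, and the hindered trisubstituted alkene may be carbonylated slowly or with poor enantioface selection. The sense of induction of DIOP cannot be predicted with certainty, and its two enantiomers are equally available.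

The fallback sets out from 4-(benzyloxy)benzaldehyde 21 and returns at acid 12; it builds the ring-A lactone by the carbene-catalysed annulation instead. Condensation of 21 with commercial 3,5-bis(benzyloxy)phenol and TolSO2Na in HCO2H should give the sulfone 3,5-bis(benzyloxy)-2-{[4-(benzyloxy)phenyl](4-methylbenzenesulfonyl)methyl}phenol F1, to be freed from any para-substituted isomer by crystallisation. With Cs2CO3 this releases the o-quinone methide 3,5-bis(benzyloxy)-6-[4-(benzyloxy)benzylidene]cyclohexa-2,4-dien-1-one F2. It is trapped by the azolium enolate that the triazolium salt (antipode chosen for 3S,4S) forms from tert-butyl 4-(1H-imidazol-1-yl)-4-oxobutanoate F3, itself made in the flask from commercial 4-tert-butoxy-4-oxobutanoic acid and CDI. The cis-selective [4+2] annulation should give tert-butyl 2-{(3S,4S)-5,7-bis(benzyloxy)-4-[4-(benzyloxy)phenyl]-2-oxochroman-3-yl}acetate F4, and CF3CO2H in CH2Cl2 cleaves the tert-butyl ester to 12.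

Step 14. Facial control relative to the existing C3 centre may be poor, and the hindered quinone methide may react through its other exocyclic geometry and give the 3',4'-trans lactone. The base may also epimerise C3, or acylate the sulfone phenol before it eliminates.

The fallback sets out from aldehyde 11 and returns at bis-lactone 26; it uses no carbene and no acid enolate. TBSOTf and Et3N at −78 °C should convert 11 into the (Z)-silyl enol ether (3R,4S)-5,7-bis(benzyloxy)-4-[4-(benzyloxy)phenyl]-3-[(Z)-2-(tert-butyldimethylsilyloxy)ethenyl]chroman-2-one F5. As the electron-rich partner it undergoes a thermal endo hetero-Diels–Alder reaction with inverse electron demand with o-quinone methide 25, released as in step 14 from sulfone 23 by Cs2CO3, to give the all-cis 2-silyloxychroman F6. Pyridinium chlorochromate (C5H5NH[CrO3Cl]) then oxidises the silyl acetal to lactone 26. The face is chosen here by the C3 stereocentre alone, so C3'/C4' diastereomers may have to be separated.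

Step 4. The push–pull phenoxide enal may lose its Z geometry by rotation before it is olefinated. During methanol addition, protonation at C4 instead of the carbon next to C3 would move the double bond out of C3=C4.

The fallback sets out from coumarin 4 and returns at 8; it keeps the phenol masked while the aldehyde is present. Me(MeO)NH·HCl and Me3Al should open the lactone to the Weinreb amide (2Z)-3-[2,4-bis(benzyloxy)-6-hydroxyphenyl]-3-[4-(benzyloxy)phenyl]-N-methoxy-N-methylprop-2-enamide F7. TBSCl and imidazole give its aryl tert-butyldimethylsilyl ether F8. iBu2AlH at −78 °C gives the silyl-protected (Z)-enal F9, which can neither close to a lactol nor form a phenoxide. The Wittig reaction with (methoxymethylene)triphenylphosphorane gives the silyl-protected dienyl methyl ether F10, and pyridinium p-toluenesulfonate in MeOH the silyl-protected acetal F11. K2CO3 in MeOH then removes the aryl silyl group to give 8.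

Further compounds
F1 | step 5 | 3,5-bis(benzyloxy)-2-{[4-(benzyloxy)phenyl](4-methylbenzenesulfonyl)methyl}phenol (racemic) | Cc1ccc(cc1)S(=O)(=O)C(c1ccc(OCc2ccccc2)cc1)c1c(O)cc(OCc2ccccc2)cc1OCc1ccccc1
F2 | step 5 | 3,5-bis(benzyloxy)-6-[4-(benzyloxy)benzylidene]cyclohexa-2,4-dien-1-one | O=C1C=C(OCc2ccccc2)C=C(OCc2ccccc2)C1=Cc1ccc(OCc2ccccc2)cc1
F3 | step 5 | tert-butyl 4-(1H-imidazol-1-yl)-4-oxobutanoate | CC(C)(C)OC(=O)CCC(=O)n1ccnc1
F4 | step 5 | tert-butyl 2-{(3S,4S)-5,7-bis(benzyloxy)-4-[4-(benzyloxy)phenyl]-2-oxochroman-3-yl}acetate | O=C1Oc2cc(OCc3ccccc3)cc(OCc3ccccc3)c2[C@H](c2ccc(OCc3ccccc3)cc2)[C@@H]1CC(=O)OC(C)(C)C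
F5 | step 14 | (3R,4S)-5,7-bis(benzyloxy)-4-[4-(benzyloxy)phenyl]-3-[(Z)-2-(tert-butyldimethylsilyloxy)ethenyl]chroman-2-one | O=C1Oc2cc(OCc3ccccc3)cc(OCc3ccccc3)c2[C@H](c2ccc(OCc3ccccc3)cc2)[C@@H]1/C=C\O[Si](C)(C)C(C)(C)C
F6 | step 14 | (3R,4S)-5,7-bis(benzyloxy)-4-[4-(benzyloxy)phenyl]-3-{(2R,3S,4R)-5,6,7,8-tetrakis(benzyloxy)-4-[4-(benzyloxy)phenyl]-2-(tert-butyldimethylsilyloxy)chroman-3-yl}chroman-2-one | O=C1Oc2cc(OCc3ccccc3)cc(OCc3ccccc3)c2[C@H](c2ccc(OCc3ccccc3)cc2)[C@@H]1[C@H]1[C@@H](O[Si](C)(C)C(C)(C)C)Oc2c(OCc3ccccc3)c(OCc3ccccc3)c(OCc3ccccc3)c(OCc3ccccc3)c2[C@H]1c1ccc(OCc2ccccc2)cc1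
F7 | step 4 | (2Z)-3-[2,4-bis(benzyloxy)-6-hydroxyphenyl]-3-[4-(benzyloxy)phenyl]-N-methoxy-N-methylprop-2-enamide | CON(C)C(=O)/C=C(\c1c(O)cc(OCc2ccccc2)cc1OCc1ccccc1)c1ccc(OCc2ccccc2)cc1
F8 | step 4 | (2Z)-3-[2,4-bis(benzyloxy)-6-(tert-butyldimethylsilyloxy)phenyl]-3-[4-(benzyloxy)phenyl]-N-methoxy-N-methylprop-2-enamide | CON(C)C(=O)/C=C(\c1c(O[Si](C)(C)C(C)(C)C)cc(OCc2ccccc2)cc1OCc1ccccc1)c1ccc(OCc2ccccc2)cc1
F9 | step 4 | (2Z)-3-[2,4-bis(benzyloxy)-6-(tert-butyldimethylsilyloxy)phenyl]-3-[4-(benzyloxy)phenyl]prop-2-enal | O=C/C=C(\c1c(O[Si](C)(C)C(C)(C)C)cc(OCc2ccccc2)cc1OCc1ccccc1)c1ccc(OCc2ccccc2)cc1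
F10 | step 4 | tert-butyl{3,5-bis(benzyloxy)-2-[(1Z)-1-[4-(benzyloxy)phenyl]-4-methoxybuta-1,3-dien-1-yl]phenoxy}dimethylsilane (enol ether double bond as E/Z mixture) | COC=C/C=C(\c1c(O[Si](C)(C)C(C)(C)C)cc(OCc2ccccc2)cc1OCc1ccccc1)c1ccc(OCc2ccccc2)cc1
F11 | step 4 | tert-butyl{3,5-bis(benzyloxy)-2-[(1Z)-1-[4-(benzyloxy)phenyl]-4,4-dimethoxybut-1-en-1-yl]phenoxy}dimethylsilane | COC(OC)C/C=C(\c1c(O[Si](C)(C)C(C)(C)C)cc(OCc2ccccc2)cc1OCc1ccccc1)c1ccc(OCc2ccccc2)cc1
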